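**Retrosynthetic overview**

1. The C50 chain is cut last at C7=C8 (Wittig) into a C1–C7 epoxy-enal, with C1–O as its triethylsilyl ether, and the ylide of a C8–C1' decaenyl phosphonium salt that already carries the (2'S) end group; fluoride then frees C1–OH.
2. The only ring, the oxirane C3–O–C4, lies directly beside C5. With C5 as a methyl ketone, C3=C4 is the single electron-poor alkene of the left fragment while the 3-methylbut-2-enyl alkene on C2 is electron-rich, so a nucleophilic, catalyst-controlled epoxidation of that enone closes the ring and sets C3 and C4.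
3. The enone comes from (S)-α-terpineol, which supplies C2: silylation, ozonolysis of the ring alkene, aldehyde-selective isopropylidene Wittig, Saegusa–Ito desaturation. The epoxy ketone is then extended by HWE (C6, C7), reduction and oxidation.
4. The right half comes from (R)-α-terpineol by the same ring opening and Wittig (one batch of ylide serves both series), then alkene hydration, Saegusa–Ito, vinyl addition, allylic phosphonium salt (C7'), Wittig with crocetindialdehyde (C8–C8'), reduction and a second salt formation at C8.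
5. Ring order: one ring only, the oxirane, closed in step 7.

Key step: step 7

Assumption: both α-terpineol enantiomers are used as enantiopure commercial lots and all-E crocetindialdehyde is bought as the C8–C8' block; steps 1–2 and 11–12 are run in parallel so that one freshly made batch of ylide 6 serves both Wittig reactions on the same day; carotenoid numbering (C1–C15, primed for the right half) is used for all intermediates.

**Route**

Step 1
Reactants: 1 (S)-α-terpineol
Product: 2 triethyl({2-[(1S)-4-methylcyclohex-3-en-1-yl]propan-2-yl}oxy)silane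
Conditions: Et3SiOTf, 2,6-lutidine, CH2Cl2, −78 → 0 °C
Reagents that add atoms: triethylsilyl trifluoromethanesulfonate, CC[Si](CC)(CC)OS(=O)(=O)C(F)(F)F
Why: Silyl triflate silylation of a hindered tertiary alcohol leaves the trisubstituted alkene and the stereocentre (the later C2) alone and prevents lactol or hemiketal formation after the ring is cleaved.

Step 2
Reactants: 2 triethyl({2-[(1S)-4-methylcyclohex-3-en-1-yl]propan-2-yl}oxy)silane
Product: 4 (3S)-6-oxo-3-[2-(triethylsilyloxy)propan-2-yl]heptanal, via secondary ozonide 3 (not isolated)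
Conditions: O3, CH2Cl2, −78 °C; then Me2S, −78 °C → rt
Reagents that add atoms: ozone, [O-][O+]=O
Why: Ozonolysis with reductive work-up cleaves the only C=C into a methyl ketone and an aldehyde on two different arms of the stereocentre, which is β to the aldehyde and γ to the ketone and therefore cannot epimerise by enolisation.

Step 3
Reactants: 5 isopropyltriphenylphosphonium iodide
Product: 6 isopropylidenetriphenylphosphorane (titrated THF solution, kept under argon and divided between steps 4 and 13)
Conditions: n-BuLi, THF, 0 °C, Ar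
Reagents that add atoms: none
Why: Deprotonation of the α-C–H of the phosphonium salt by n-butyllithium gives the non-stabilised ylide, which persists in dry THF under argon for the hours needed to serve the two parallel Wittig olefinations.

Step 4
Reactants: 4 (3S)-6-oxo-3-[2-(triethylsilyloxy)propan-2-yl]heptanal; 6 isopropylidenetriphenylphosphorane
Product: 7 (5S)-8-methyl-5-[2-(triethylsilyloxy)propan-2-yl]non-7-en-2-one
Conditions: 6 (1.0 equiv, THF solution from step 3), THF, −78 → 0 °C
Reagents that add atoms: isopropylidenetriphenylphosphorane (6), CC(C)=P(c1ccccc1)(c1ccccc1)c1ccccc1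
Why: Wittig olefination with one equivalent of a non-stabilised ylide at low temperature should take the aldehyde in preference to the methyl ketone and installs the prenyl terminus without creating a stereocentre.

Step 5
Reactants: 7 (5S)-8-methyl-5-[2-(triethylsilyloxy)propan-2-yl]non-7-en-2-one
Product: 8 (2Z,5R)-8-methyl-5-[2-(triethylsilyloxy)propan-2-yl]-2-(trimethylsilyloxy)nona-2,7-diene
Conditions: Me3SiCl, NaI, Et3N, MeCN, rt; pentane extraction, used crude
Reagents that add atoms: chlorotrimethylsilane, C[Si](C)(C)Cl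
Why: Silyl enol ether formation under equilibrating conditions should favour the more substituted internal enol silane of the methyl ketone (mainly Z; the geometry is irrelevant), and any terminal isomer merely returns ketone 7 in step 6 and is recycled.

Step 6
Reactants: 8 (2Z,5R)-8-methyl-5-[2-(triethylsilyloxy)propan-2-yl]-2-(trimethylsilyloxy)nona-2,7-diene
Product: 9 (3E,5R)-8-methyl-5-[2-(triethylsilyloxy)propan-2-yl]nona-3,7-dien-2-one
Conditions: Pd(OAc)2 (20 mol %), O2 (1 atm), DMSO, rt
Reagents that add atoms: none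
Why: Saegusa–Ito oxidation, in which the enol silane gives a divalent palladium enolate that loses a β-hydride from C3 to form the conjugated (E)-enone while oxygen reoxidises zerovalent palladium, leaves the isolated prenyl alkene and the silyl ether untouched.

Step 7
Reactants: 9 (3E,5R)-8-methyl-5-[2-(triethylsilyloxy)propan-2-yl]nona-3,7-dien-2-one; 10 tert-butyl hydroperoxide
Product: 11 1-[(2S,3R)-3-[(3R)-2,6-dimethyl-2-(triethylsilyloxy)hept-5-en-3-yl]oxiran-2-yl]ethan-1-one
Conditions: La(OCH(CH3)2)3 (10 mol %), (R)-BINOL (10 mol %), Ph3As=O (10 mol %), 10 (anhydrous, in decane), 4 Å MS, THF, rt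
Reagents that add atoms: tert-butyl hydroperoxide (10), CC(C)(C)OO
Why: A tert-butylperoxide ligand on lanthanum is delivered to the β-carbon C3 (1,4-addition), and the metal enolate so formed displaces tert-butoxide from the O–O bond through C4, a 3-exo-tet closure that completes the oxirane with its C3–O and C4–O bonds. The closest known reaction type is the catalytic Weitz–Scheffer epoxidation of acyclic (E)-α,β-unsaturated methyl ketones with an alkyl hydroperoxide under a lanthanide–BINOL–arsine oxide catalyst. Because the C3–C4 bond of the enolate can rotate before closure, the trans-disubstituted oxirane is expected, as it is from the E alkene. The configuration at C3, and through the trans closure at C4, is set by the chiral lanthanum–(R)-BINOL pocket, the ligand antipode expected to give the α-S, β-R epoxy ketone. In the conformer that minimises allylic strain (C2–H in the alkene plane) the silyloxyisopropyl group shields one face, and attack on the open face leads to the same C3 configuration, so ligand and substrate should be matched. The step needs chemoselectivity between two alkenes and facial selectivity at C3: the first is secured because only C3=C4 is conjugated to the C5 ketone and a peroxide anion ignores the electron-rich prenyl alkene, the second by the matched pairing just described.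

Step 8
Reactants: 11 1-[(2S,3R)-3-[(3R)-2,6-dimethyl-2-(triethylsilyloxy)hept-5-en-3-yl]oxiran-2-yl]ethan-1-one; 12 triethyl phosphonoacetate
Product: 14 ethyl (2E)-3-[(2R,3R)-3-[(3R)-2,6-dimethyl-2-(triethylsilyloxy)hept-5-en-3-yl]oxiran-2-yl]but-2-enoate, via sodium phosphonate 13 (not isolated)
Conditions: 12, NaH, THF, 0 °C; then 11, 0 °C → rt
Reagents that add atoms: triethyl phosphonoacetate (12), CCOC(=O)CP(=O)(OCC)OCC
Why: Horner–Wadsworth–Emmons olefination of the activated α,β-epoxy methyl ketone adds C6 and C7 and should favour the (E)-enoate (ester trans to the larger oxiranyl group), the minor Z isomer being removed by chromatography, while the oxirane C–H is not acidic enough to be removed by the phosphonate anion.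

Step 9
Reactants: 14 ethyl (2E)-3-[(2R,3R)-3-[(3R)-2,6-dimethyl-2-(triethylsilyloxy)hept-5-en-3-yl]oxiran-2-yl]but-2-enoate
Product: 15 (2E)-3-[(2R,3R)-3-[(3R)-2,6-dimethyl-2-(triethylsilyloxy)hept-5-en-3-yl]oxiran-2-yl]but-2-en-1-ol
Conditions: i-Bu2AlH (2.2 equiv), CH2Cl2, −78 °C; aq. potassium sodium tartrate
Reagents that add atoms: none
Why: Hydride reduction of the conjugated ester by 1,2-delivery at −78 °C should be faster than opening of the vinyl oxirane, and the neutral tartrate work-up protects the acid-labile epoxide.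

Step 10
Reactants: 15 (2E)-3-[(2R,3R)-3-[(3R)-2,6-dimethyl-2-(triethylsilyloxy)hept-5-en-3-yl]oxiran-2-yl]but-2-en-1-ol
Product: 16 (2E)-3-[(2R,3R)-3-[(3R)-2,6-dimethyl-2-(triethylsilyloxy)hept-5-en-3-yl]oxiran-2-yl]but-2-enal
Conditions: MnO2, CH2Cl2, rt
Reagents that add atoms: none
Why: Allylic oxidation with MnO2 is neutral and heterogeneous, takes only the primary allylic alcohol to the enal with retention of alkene geometry, and spares the epoxide, silyl ether and prenyl alkene.

Step 11
Reactants: 17 (R)-α-terpineol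
Product: 18 triethyl({2-[(1R)-4-methylcyclohex-3-en-1-yl]propan-2-yl}oxy)silane
Conditions: Et3SiOTf, 2,6-lutidine, CH2Cl2, −78 → 0 °C
Reagents that add atoms: triethylsilyl trifluoromethanesulfonate, CC[Si](CC)(CC)OS(=O)(=O)C(F)(F)F
Why: The same tertiary-alcohol silylation as in step 1 on the antipode, whose stereocentre becomes C2' of the right end group.

Step 12
Reactants: 18 triethyl({2-[(1R)-4-methylcyclohex-3-en-1-yl]propan-2-yl}oxy)silane
Product: 20 (3R)-6-oxo-3-[2-(triethylsilyloxy)propan-2-yl]heptanal, via secondary ozonide 19 (not isolated)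
Conditions: O3, CH2Cl2, −78 °C; then Me2S, −78 °C → rt
Reagents that add atoms: ozone, [O-][O+]=O
Why: Ozonolysis with reductive work-up as in step 2 gives the enantiomeric keto-aldehyde without risk to the stereocentre.

Step 13
Reactants: 20 (3R)-6-oxo-3-[2-(triethylsilyloxy)propan-2-yl]heptanal; 6 isopropylidenetriphenylphosphorane
Product: 21 (5R)-8-methyl-5-[2-(triethylsilyloxy)propan-2-yl]non-7-en-2-one
Conditions: 6 (1.0 equiv, THF solution from step 3), THF, −78 → 0 °C
Reagents that add atoms: isopropylidenetriphenylphosphorane (6), CC(C)=P(c1ccccc1)(c1ccccc1)c1ccccc1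
Why: Aldehyde-selective Wittig olefination as in step 4 brings in the carbons of the later 3-hydroxy-3-methylbutyl side chain.

Step 14
Reactants: 21 (5R)-8-methyl-5-[2-(triethylsilyloxy)propan-2-yl]non-7-en-2-one
Product: 22 (5S)-8-hydroxy-8-methyl-5-[2-(triethylsilyloxy)propan-2-yl]nonan-2-one
Conditions: Co(acac)2 (20 mol %), PhSiH3, O2 (1 atm), i-PrOH, rt
Reagents that add atoms: dioxygen, O=O
Why: Mukaiyama hydration (cobalt-hydride hydrogen-atom transfer to the trisubstituted alkene, capture of the tertiary radical by O2, reduction of the peroxide by silane) gives the Markovnikov tertiary alcohol and tolerates the ketone and silyl ether, and it is placed here because the same conditions would reduce the later enone.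

Step 15
Reactants: 22 (5S)-8-hydroxy-8-methyl-5-[2-(triethylsilyloxy)propan-2-yl]nonan-2-one
Product: 23 (2Z,5S)-8-methyl-5-[2-(triethylsilyloxy)propan-2-yl]-2,8-bis(trimethylsilyloxy)non-2-ene
Conditions: Me3SiCl (3 equiv), NaI, Et3N, MeCN, rt; pentane extraction, used crude
Reagents that add atoms: chlorotrimethylsilane, C[Si](C)(C)Cl
Why: The equilibrating enol silane formation of step 5, run with excess reagent so that the new tertiary alcohol is capped as its trimethylsilyl ether in the same operation.

Step 16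
Reactants: 23 (2Z,5S)-8-methyl-5-[2-(triethylsilyloxy)propan-2-yl]-2,8-bis(trimethylsilyloxy)non-2-ene
Product: 24 (3E,5S)-8-methyl-5-[2-(triethylsilyloxy)propan-2-yl]-8-(trimethylsilyloxy)non-3-en-2-one
Conditions: Pd(OAc)2 (20 mol %), O2 (1 atm), DMSO, rt
Reagents that add atoms: none
Why: Saegusa–Ito oxidation as in step 6 forms the C3'=C4' (E)-alkene conjugated to the C5' ketone under neutral conditions that both silyl ethers should survive.

Step 17
Reactants: 24 (3E,5S)-8-methyl-5-[2-(triethylsilyloxy)propan-2-yl]-8-(trimethylsilyloxy)non-3-en-2-one; 25 vinylmagnesium bromide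
Product: 26 (4E,6S)-3,9-dimethyl-6-[2-(triethylsilyloxy)propan-2-yl]-9-(trimethylsilyloxy)deca-1,4-dien-3-ol (both C3 epimers)
Conditions: 25, THF, −78 → 0 °C; aq. NH4Cl
Reagents that add atoms: vinylmagnesium bromide (25), C=C[Mg]Br
Why: Grignard 1,2-addition to the carbonyl of an enone whose β-carbon is blocked by the branched C2' gives the tertiary bis-allylic carbinol, and the unselective new centre at C5' is immaterial because it becomes sp2 in step 18.

Step 18
Reactants: 26 (4E,6S)-3,9-dimethyl-6-[2-(triethylsilyloxy)propan-2-yl]-9-(trimethylsilyloxy)deca-1,4-dien-3-ol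
Product: 27 [(2E,4E,6S)-9-hydroxy-6-(2-hydroxypropan-2-yl)-3,9-dimethyldeca-2,4-dien-1-yl]triphenylphosphonium bromide
Conditions: PPh3·HBr (1.2 equiv), MeOH, 0 °C → rt; crystallisation
Reagents that add atoms: triphenylphosphonium bromide (PPh3·HBr), [PH+](c1ccccc1)(c1ccccc1)c1ccccc1.[Br-]
Why: Acid-mediated allylic phosphonium salt formation with allylic transposition, in which the carbinol ionises to a pentadienyl cation that PPh3 captures irreversibly at the unhindered C7' terminus (reversibly formed ethers re-ionise), should give the conjugated diene salt, mainly 5'E, while the methanolic acid cleaves both silyl ethers and C2', outside the cation, keeps its configuration.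

Step 19
Reactants: 27 [(2E,4E,6S)-9-hydroxy-6-(2-hydroxypropan-2-yl)-3,9-dimethyldeca-2,4-dien-1-yl]triphenylphosphonium bromide; 28 crocetindialdehyde
Product: 31 (all-E,22S)-25-hydroxy-22-(2-hydroxypropan-2-yl)-2,6,11,15,19,25-hexamethylhexacosa-2,4,6,8,10,12,14,16,18,20-decaenal, via dienyl ylide 29 (not isolated), via 7'Z aldehyde 30 (not isolated)
Conditions: 28 (3 equiv), NaOMe, CH2Cl2/MeOH, 0 °C → rt; then heptane, 80 °C, Ar, dark
Reagents that add atoms: crocetindialdehyde (28), O=C/C(C)=C/C=C/C(C)=C/C=C/C=C(C)/C=C/C=C(C)/C=O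
Why: Wittig olefination of the semi-stabilised ylide with one aldehyde of the symmetrical C20 dialdehyde, used in excess and recovered to favour mono-olefination, forms C7'=C8' as an E/Z mixture whose Z isomer is a hindered cis-alkene (C9' methyl against C6'–H) and should isomerise to all-E on heating.

Step 20
Reactants: 31 (all-E,22S)-25-hydroxy-22-(2-hydroxypropan-2-yl)-2,6,11,15,19,25-hexamethylhexacosa-2,4,6,8,10,12,14,16,18,20-decaenal
Product: 32 (all-E,22S)-22-(2-hydroxypropan-2-yl)-2,6,11,15,19,25-hexamethylhexacosa-2,4,6,8,10,12,14,16,18,20-decaene-1,25-diol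
Conditions: NaBH4, MeOH/CH2Cl2, 0 °C
Reagents that add atoms: none
Why: Borohydride 1,2-reduction of the polyenal gives the primary allylic alcohol without touching the polyene or the tertiary alcohols.

Step 21
Reactants: 32 (all-E,22S)-22-(2-hydroxypropan-2-yl)-2,6,11,15,19,25-hexamethylhexacosa-2,4,6,8,10,12,14,16,18,20-decaene-1,25-diol
Product: 33 [(all-E,22S)-25-hydroxy-22-(2-hydroxypropan-2-yl)-2,6,11,15,19,25-hexamethylhexacosa-2,4,6,8,10,12,14,16,18,20-decaen-1-yl]triphenylphosphonium bromide
Conditions: PPh3·HBr, MeOH/CH2Cl2, 0 °C → rt, dark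
Reagents that add atoms: triphenylphosphonium bromide (PPh3·HBr), [PH+](c1ccccc1)(c1ccccc1)c1ccccc1.[Br-]
Why: The acid-mediated phosphonium salt formation used for retinol-type polyenols should capture the delocalised polyenyl cation at the primary C8 terminus, the only position that keeps the whole decaene conjugated, while the unactivated tertiary alcohols do not ionise at this temperature.

Step 22
Reactants: 33 [(all-E,22S)-25-hydroxy-22-(2-hydroxypropan-2-yl)-2,6,11,15,19,25-hexamethylhexacosa-2,4,6,8,10,12,14,16,18,20-decaen-1-yl]triphenylphosphonium bromide; 16 (2E)-3-[(2R,3R)-3-[(3R)-2,6-dimethyl-2-(triethylsilyloxy)hept-5-en-3-yl]oxiran-2-yl]but-2-enal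
Product: 36 1-O-triethylsilyl ether of the target (all-E; 2R,3R,4R,2'S), via polyenyl ylide 34 (not isolated), via 7Z isomer 35 (not isolated)
Conditions: NaOMe, CH2Cl2/MeOH, −10 °C → rt; then heptane/EtOAc, 70 °C, Ar, dark
Reagents that add atoms: none
Why: Wittig olefination forms C7=C8 and completes the C50 skeleton with the base-sensitive oxirane on the aldehyde partner, where it cannot undergo the vinylogous β-elimination it would suffer beside an ylide carbon, and the hindered 7Z isomer should equilibrate thermally to all-E without affecting the four stereocentres.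

Step 23
Reactants: 36 1-O-triethylsilyl ether of the target
Product: 37 CNP0268815.3, (all-E,2R,3R,4R,2'S)-3,4-epoxy-2'-(3-hydroxy-3-methylbutyl)-2-(3-methylbut-2-en-1-yl)-3',4'-didehydro-1,2,3,4,1',2'-hexahydro-ψ,ψ-carotene-1,1'-diol
Conditions: Bu4NF, THF, 0 °C → rt, dark
Reagents that add atoms: none
Why: Fluoride desilylation cleaves the tertiary Si–O bond without acid, which matters because an oxirane attached directly to the polyene would open to a polyenyl cation under acidic deprotection.

**Compound list**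

1 | (S)-α-terpineol, 2-[(1S)-4-methylcyclohex-3-en-1-yl]propan-2-ol | CC1=CC[C@H](CC1)C(C)(C)O | starting material
2 | triethyl({2-[(1S)-4-methylcyclohex-3-en-1-yl]propan-2-yl}oxy)silane | CC1=CC[C@H](CC1)C(C)(C)O[Si](CC)(CC)CC | intermediate
3 | secondary ozonide of 2, 1-methyl-4-[2-(triethylsilyloxy)propan-2-yl]-7,8,9-trioxabicyclo[4.2.1]nonane (C4 as in 2, both bridgehead diastereomers; not isolated) | CC12CC[C@@H](CC(O1)OO2)C(C)(C)O[Si](CC)(CC)CC | intermediate
4 | (3S)-6-oxo-3-[2-(triethylsilyloxy)propan-2-yl]heptanal | O=CC[C@H](CCC(C)=O)C(C)(C)O[Si](CC)(CC)CC | intermediate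
5 | isopropyltriphenylphosphonium iodide | CC(C)[P+](c1ccccc1)(c1ccccc1)c1ccccc1.[I-] | starting material
6 | isopropylidenetriphenylphosphorane (THF solution, one batch used for steps 4 and 13) | CC(C)=P(c1ccccc1)(c1ccccc1)c1ccccc1 | intermediate
7 | (5S)-8-methyl-5-[2-(triethylsilyloxy)propan-2-yl]non-7-en-2-one | CC(C)=CC[C@H](CCC(C)=O)C(C)(C)O[Si](CC)(CC)CC | intermediate
8 | (2Z,5R)-8-methyl-5-[2-(triethylsilyloxy)propan-2-yl]-2-(trimethylsilyloxy)nona-2,7-diene | CC(C)=CC[C@H](C/C=C(/C)O[Si](C)(C)C)C(C)(C)O[Si](CC)(CC)CC | intermediate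
9 | (3E,5R)-8-methyl-5-[2-(triethylsilyloxy)propan-2-yl]nona-3,7-dien-2-one (key-step precursor) | CC(C)=CC[C@H](/C=C/C(C)=O)C(C)(C)O[Si](CC)(CC)CC | intermediate
10 | tert-butyl hydroperoxide | CC(C)(C)OO | starting material
11 | 1-[(2S,3R)-3-[(3R)-2,6-dimethyl-2-(triethylsilyloxy)hept-5-en-3-yl]oxiran-2-yl]ethan-1-one (key-step product; carotenoid C2 R, C3 R, C4 S) | CC(C)=CC[C@H]([C@H]1O[C@@H]1C(C)=O)C(C)(C)O[Si](CC)(CC)CC | intermediate
12 | triethyl phosphonoacetate | CCOC(=O)CP(=O)(OCC)OCC | starting material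
13 | sodium salt of triethyl phosphonoacetate (not isolated) | CCOC(=O)[CH-]P(=O)(OCC)OCC.[Na+] | intermediate
14 | ethyl (2E)-3-[(2R,3R)-3-[(3R)-2,6-dimethyl-2-(triethylsilyloxy)hept-5-en-3-yl]oxiran-2-yl]but-2-enoate | CC(C)=CC[C@H]([C@H]1O[C@@H]1/C(C)=C/C(=O)OCC)C(C)(C)O[Si](CC)(CC)CC | intermediate
15 | (2E)-3-[(2R,3R)-3-[(3R)-2,6-dimethyl-2-(triethylsilyloxy)hept-5-en-3-yl]oxiran-2-yl]but-2-en-1-ol | CC(C)=CC[C@H]([C@H]1O[C@@H]1/C(C)=C/CO)C(C)(C)O[Si](CC)(CC)CC | intermediate
16 | (2E)-3-[(2R,3R)-3-[(3R)-2,6-dimethyl-2-(triethylsilyloxy)hept-5-en-3-yl]oxiran-2-yl]but-2-enal (C1–C7 epoxy-enal) | CC(C)=CC[C@H]([C@H]1O[C@@H]1/C(C)=C/C=O)C(C)(C)O[Si](CC)(CC)CC | intermediate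
17 | (R)-α-terpineol, 2-[(1R)-4-methylcyclohex-3-en-1-yl]propan-2-ol | CC1=CC[C@@H](CC1)C(C)(C)O | starting material
18 | triethyl({2-[(1R)-4-methylcyclohex-3-en-1-yl]propan-2-yl}oxy)silane | CC1=CC[C@@H](CC1)C(C)(C)O[Si](CC)(CC)CC | intermediate
19 | secondary ozonide of 18 (C4 as in 18, both bridgehead diastereomers; not isolated) | CC12CC[C@H](CC(O1)OO2)C(C)(C)O[Si](CC)(CC)CC | intermediate
20 | (3R)-6-oxo-3-[2-(triethylsilyloxy)propan-2-yl]heptanal | O=CC[C@@H](CCC(C)=O)C(C)(C)O[Si](CC)(CC)CC | intermediate
21 | (5R)-8-methyl-5-[2-(triethylsilyloxy)propan-2-yl]non-7-en-2-one | CC(C)=CC[C@@H](CCC(C)=O)C(C)(C)O[Si](CC)(CC)CC | intermediate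
22 | (5S)-8-hydroxy-8-methyl-5-[2-(triethylsilyloxy)propan-2-yl]nonan-2-one | CC(C)(O)CC[C@@H](CCC(C)=O)C(C)(C)O[Si](CC)(CC)CC | intermediate
23 | (2Z,5S)-8-methyl-5-[2-(triethylsilyloxy)propan-2-yl]-2,8-bis(trimethylsilyloxy)non-2-ene | C[Si](C)(C)OC(C)(C)CC[C@@H](C/C=C(/C)O[Si](C)(C)C)C(C)(C)O[Si](CC)(CC)CC | intermediate
24 | (3E,5S)-8-methyl-5-[2-(triethylsilyloxy)propan-2-yl]-8-(trimethylsilyloxy)non-3-en-2-one | C[Si](C)(C)OC(C)(C)CC[C@@H](/C=C/C(C)=O)C(C)(C)O[Si](CC)(CC)CC | intermediate
25 | vinylmagnesium bromide | C=C[Mg]Br | starting material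
26 | (4E,6S)-3,9-dimethyl-6-[2-(triethylsilyloxy)propan-2-yl]-9-(trimethylsilyloxy)deca-1,4-dien-3-ol (both C3 epimers) | C[Si](C)(C)OC(C)(C)CC[C@@H](/C=C/C(C)(O)C=C)C(C)(C)O[Si](CC)(CC)CC | intermediate
27 | [(2E,4E,6S)-9-hydroxy-6-(2-hydroxypropan-2-yl)-3,9-dimethyldeca-2,4-dien-1-yl]triphenylphosphonium bromide (C7' salt) | CC(C)(O)CC[C@@H](/C=C/C(C)=C/C[P+](c1ccccc1)(c1ccccc1)c1ccccc1)C(C)(C)O.[Br-] | intermediate
28 | crocetindialdehyde, (all-E)-2,6,11,15-tetramethylhexadeca-2,4,6,8,10,12,14-heptaenedial | O=C/C(C)=C/C=C/C(C)=C/C=C/C=C(C)/C=C/C=C(C)/C=O | starting material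
29 | ylide of 27 (not isolated) | CC(C)(O)CC[C@@H](/C=C/C(C)=C/C=P(c1ccccc1)(c1ccccc1)c1ccccc1)C(C)(C)O | intermediate
30 | (7'Z)-isomer of 31, carotenoid numbering (not isolated) | O=C/C(C)=C/C=C/C(C)=C/C=C/C=C(C)/C=C/C=C(C)/C=C\C=C(C)\C=C\[C@H](CCC(C)(C)O)C(C)(C)O | intermediate
31 | (all-E,22S)-25-hydroxy-22-(2-hydroxypropan-2-yl)-2,6,11,15,19,25-hexamethylhexacosa-2,4,6,8,10,12,14,16,18,20-decaenal (C8 aldehyde, C8–C1') | O=C/C(C)=C/C=C/C(C)=C/C=C/C=C(C)/C=C/C=C(C)/C=C/C=C(C)/C=C/[C@H](CCC(C)(C)O)C(C)(C)O | intermediate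
32 | (all-E,22S)-22-(2-hydroxypropan-2-yl)-2,6,11,15,19,25-hexamethylhexacosa-2,4,6,8,10,12,14,16,18,20-decaene-1,25-diol | OC/C(C)=C/C=C/C(C)=C/C=C/C=C(C)/C=C/C=C(C)/C=C/C=C(C)/C=C/[C@H](CCC(C)(C)O)C(C)(C)O | intermediate
33 | [(all-E,22S)-25-hydroxy-22-(2-hydroxypropan-2-yl)-2,6,11,15,19,25-hexamethylhexacosa-2,4,6,8,10,12,14,16,18,20-decaen-1-yl]triphenylphosphonium bromide (C8 salt) | [Br-].c1ccccc1[P+](c1ccccc1)(c1ccccc1)C/C(C)=C/C=C/C(C)=C/C=C/C=C(C)/C=C/C=C(C)/C=C/C=C(C)/C=C/[C@H](CCC(C)(C)O)C(C)(C)O | intermediate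
34 | ylide of 33 (not isolated) | c1ccccc1P(c1ccccc1)(c1ccccc1)=C/C(C)=C/C=C/C(C)=C/C=C/C=C(C)/C=C/C=C(C)/C=C/C=C(C)/C=C/[C@H](CCC(C)(C)O)C(C)(C)O | intermediate
35 | (7Z)-isomer of 36 (not isolated) | CC(C)=CC[C@H]([C@H]1O[C@@H]1/C(C)=C/C=C\C(C)=C\C=C\C(C)=C\C=C\C=C(C)\C=C\C=C(C)\C=C\C=C(C)\C=C\[C@H](CCC(C)(C)O)C(C)(C)O)C(C)(C)O[Si](CC)(CC)CC | intermediate
36 | 1-O-triethylsilyl ether of the target (all-E; 2R,3R,4R,2'S) | CC(C)=CC[C@H]([C@H]1O[C@@H]1/C(C)=C/C=C/C(C)=C/C=C/C(C)=C/C=C/C=C(C)/C=C/C=C(C)/C=C/C=C(C)/C=C/[C@H](CCC(C)(C)O)C(C)(C)O)C(C)(C)O[Si](CC)(CC)CC | intermediate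
37 | CNP0268815.3, (all-E,2R,3R,4R,2'S)-3,4-epoxy-2'-(3-hydroxy-3-methylbutyl)-2-(3-methylbut-2-en-1-yl)-3',4'-didehydro-1,2,3,4,1',2'-hexahydro-ψ,ψ-carotene-1,1'-diol | CC(C)=CC[C@H]([C@H]1O[C@@H]1/C(C)=C/C=C/C(C)=C/C=C/C(C)=C/C=C/C=C(C)/C=C/C=C(C)/C=C/C=C(C)/C=C/[C@H](CCC(C)(C)O)C(C)(C)O)C(C)(C)O | target

**Step count and risks**

Total step count: 23 (steps 1–2 and 4–10 left fragment, step 3 the ylide batch shared by both series, steps 11–21 right fragment, steps 22–23 union and deprotection). Longest linear sequence: 13 steps (steps 11–23, from (R)-α-terpineol).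

Steps most likely to fail:

Step 7. The peroxide may add slowly or with poor facial selectivity to the γ-branched C3, or the basic lanthanum alkoxide may deconjugate the enone by γ-deprotonation before epoxidation. The fallback replaces the nucleophilic epoxidation by a hydroxyl-directed electrophilic one. It sets out from 9: CBS reduction ((S)-2-methyl-CBS-oxazaborolidine, catecholborane, toluene, −78 °C, which does not hydroborate the prenyl alkene) should give the (2R,3E,5R)-allylic alcohol F1. Sharpless asymmetric epoxidation (Ti(OCH(CH3)2)4, D-(−)-diisopropyl tartrate, tert-butyl hydroperoxide, 4 Å MS, CH2Cl2, −20 °C) is the matched pairing for the (R)-carbinol, touches only the allylic-alcohol alkene, and should give the anti epoxy alcohol F2 with the required C3 and C4 configuration. Dess–Martin periodinane with NaHCO3 in CH2Cl2 then oxidises the carbinol and the route is rejoined at 11.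

Step 21. Under acid the decaenol may be lost through retro-type double-bond migration, capture of the polyenyl cation at internal positions or by the tertiary hydroxyls, or oligomerisation. The fallback avoids ionising the alcohol. It sets out from 32: Appel bromination (CBr4, PPh3, 2,6-lutidine, CH2Cl2, −20 °C, one equivalent so that only the primary allylic hydroxyl reacts) gives the (all-E,22S)-decaenyl bromide F3, which is not stored but displaced at once by PPh3 (EtOAc/CH2Cl2, rt) in an SN2 reaction at the primary carbon. The route is rejoined at 33.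

Step 22. The highly delocalised ylide may be too weak a nucleophile at temperatures where the epoxy-enal survives methoxide, so the aldehyde is consumed by conjugate addition of methoxide or base-induced opening of the oxirane through γ-deprotonation. The fallback changes the union to an HWE reaction of a more nucleophilic phosphonate carbanion. It sets out from 32: the bromide F3, made as described for step 21, is treated with NaP(O)(OEt)2 (Michaelis–Becker, THF, 0 °C) to give the diethyl (all-E,22S)-decaenylphosphonate F4. Deprotonation with NaN(SiMe3)2 (3 equiv, THF, −78 °C, the first two equivalents taken up by the tertiary hydroxyls), addition of 16 at −78 °C and the thermal equilibration of step 22 should form C7=C8 mainly E. The route is rejoined at 36, and this branch also bypasses step 21.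

Further compounds
F1 | step 7 | (2R,3E,5R)-8-methyl-5-[2-(triethylsilyloxy)propan-2-yl]nona-3,7-dien-2-ol | CC(C)=CC[C@H](/C=C/[C@@H](C)O)C(C)(C)O[Si](CC)(CC)CC
F2 | step 7 | (1R)-1-[(2R,3R)-3-[(3R)-2,6-dimethyl-2-(triethylsilyloxy)hept-5-en-3-yl]oxiran-2-yl]ethan-1-ol | CC(C)=CC[C@H]([C@H]1O[C@@H]1[C@@H](C)O)C(C)(C)O[Si](CC)(CC)CC
F3 | step 21 | (all-E,22S)-1-bromo-22-(2-hydroxypropan-2-yl)-2,6,11,15,19,25-hexamethylhexacosa-2,4,6,8,10,12,14,16,18,20-decaen-25-ol | BrC/C(C)=C/C=C/C(C)=C/C=C/C=C(C)/C=C/C=C(C)/C=C/C=C(C)/C=C/[C@H](CCC(C)(C)O)C(C)(C)O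
F4 | step 22 | diethyl [(all-E,22S)-25-hydroxy-22-(2-hydroxypropan-2-yl)-2,6,11,15,19,25-hexamethylhexacosa-2,4,6,8,10,12,14,16,18,20-decaen-1-yl]phosphonate | CCOP(=O)(OCC)C/C(C)=C/C=C/C(C)=C/C=C/C=C(C)/C=C/C=C(C)/C=C/C=C(C)/C=C/[C@H](CCC(C)(C)O)C(C)(C)O
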